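**Plan**

- Retrosynthesis: the twelve phenols are masked as six methyl ethers and three O–CH2–O bridges. The three aryl–aryl bonds (A–B, B–C, C–D) are then cut together, leaving an open chain of four phloroglucinol ether rings joined by three formaldehyde acetals, with bromine already on ring C.
- Enabling feature: on both rings of every inter-ring bond (A/B, B/C, C/D) the carbons next to the bond carry oxygen, so one CH2 can tie each such oxygen pair. All four rings are 1,3,5-trioxygenated, so any ring carbon ortho to a bridge oxygen leads to the same skeleton. The bromine-bearing carbon of ring C sits between two oxygens and acts as a blocking group.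
- Forward: one aryloxymethyl chloride from 3,5-dimethoxyphenol builds both outer acetals, with 5-methoxyresorcinol and with its 2-bromo derivative (made by directed lithiation). The central acetal is made last. One anodic dehydrogenative coupling then closes three dibenzo-1,3-dioxepine rings (A–B, B–C, C–D), and BBr3 removes all bridges and methyl groups.
- Stereochemistry: the target has no stereocentre, so none is set; the biaryl axes form without control.

Key step: step 11

Assumption: the target is written without stereodescriptors, so its only potentially stereogenic element, the B–C axis between two unsymmetrically substituted rings, is left unspecified and the material is taken as racemic.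

**Route**

Step 1
Reactants: 1 3,5-dimethoxyphenol; 2 chloromethyl methyl sulfide
Product: 3 1,3-dimethoxy-5-[(methylsulfanyl)methoxy]benzene
Conditions: NaH, NaI (cat.), DMF, 0 °C → rt
Reagents that add atoms: none
Why: Williamson ether synthesis, in which the sodium phenoxide displaces chloride from the α-chloro sulfide (iodide-assisted SN2), the standard preparation of aryl methylthiomethyl ethers.

Step 2
Reactants: 3 1,3-dimethoxy-5-[(methylsulfanyl)methoxy]benzene
Product: 4 1-(chloromethoxy)-3,5-dimethoxybenzene
Conditions: SO2Cl2 (1.0 equiv), CH2Cl2, −78 °C; cyclohexene, −78 → 0 °C; volatiles removed, Kugelrohr distillation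
Reagents that add atoms: sulfuryl chloride, O=S(=O)(Cl)Cl
Why: Chlorinative cleavage of an O,S-acetal, in which sulfur (far more nucleophilic than the ring) is chlorinated to a chlorosulfonium ion that fragments to the aryloxymethyl cation and collapses to the chloromethyl ether, while cyclohexene captures the MeSCl released before it can sulfenylate the electron-rich ring.

Step 3
Reactants: 4 1-(chloromethoxy)-3,5-dimethoxybenzene; 5 5-methoxybenzene-1,3-diol (5-methoxyresorcinol)
Product: 6 3-[(3,5-dimethoxyphenoxy)methoxy]-5-methoxyphenol
Conditions: 5 (3 equiv), NaH (1 equiv), DMF, 0 °C → rt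
Reagents that add atoms: none
Why: Williamson-type substitution of the kind used in MOM protection, in which the monophenoxide of the symmetrical diol (kept in excess to limit double alkylation) attacks the reactive α-chloro ether at oxygen and should give the unsymmetrical diaryl formal.

Step 4
Reactants: 5 5-methoxybenzene-1,3-diol
Product: 7 1-methoxy-3,5-bis(methoxymethoxy)benzene
Conditions: NaH, MOMCl, DMF, 0 °C → rt
Reagents that add atoms: chloromethyl methyl ether (MOMCl), COCCl
Why: Standard methoxymethyl protection (Williamson alkylation of both phenoxides), which also installs the two directing groups needed for the next step.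

Step 5
Reactants: 7 1-methoxy-3,5-bis(methoxymethoxy)benzene
Product: 9 2-bromo-5-methoxy-1,3-bis(methoxymethoxy)benzene, via aryllithium 8 (not isolated)
Conditions: n-BuLi, THF, 0 °C; BrCCl2CCl2Br, −78 °C → rt
Reagents that add atoms: 1,2-dibromo-1,1,2,2-tetrachloroethane, BrC(Cl)(Cl)C(Cl)(Cl)Br (the bromine of 9); n-butyllithium, [Li]CCCC (the lithium of 8 only)
Why: Directed ortho-metalation, in which the carbon between the two OCH2OMe groups is deprotonated under double chelation and the aryllithium takes bromine from the positive-halogen donor with loss of tetrachloroethene.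

Step 6
Reactants: 9 2-bromo-5-methoxy-1,3-bis(methoxymethoxy)benzene
Product: 10 2-bromo-5-methoxybenzene-1,3-diol
Conditions: HCl (2 M in MeOH), rt → 40 °C
Reagents that add atoms: none
Why: Acid-catalysed acetal exchange with methanol should remove both MOM groups as dimethoxymethane under conditions mild enough to leave the aryl bromide and the methyl ether untouched.

Step 7
Reactants: 10 2-bromo-5-methoxybenzene-1,3-diol; 4 1-(chloromethoxy)-3,5-dimethoxybenzene
Product: 11 2-bromo-3-[(3,5-dimethoxyphenoxy)methoxy]-5-methoxyphenol
Conditions: 10 (2.5 equiv, excess recovered), NaH (1 equiv), DMF, 0 °C → rt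
Reagents that add atoms: none
Why: Williamson-type O-alkylation as in step 3; the two hydroxyls of 10 are equivalent, so mono-alkylation can give only one product.

Step 8
Reactants: 6 3-[(3,5-dimethoxyphenoxy)methoxy]-5-methoxyphenol; 2 chloromethyl methyl sulfide
Product: 12 1-[(3,5-dimethoxyphenoxy)methoxy]-3-methoxy-5-[(methylsulfanyl)methoxy]benzene
Conditions: NaH, NaI (cat.), DMF, 0 °C → rt
Reagents that add atoms: none
Why: Williamson ether synthesis as in step 1; the diaryl formal already present is inert to base.

Step 9
Reactants: 12 1-[(3,5-dimethoxyphenoxy)methoxy]-3-methoxy-5-[(methylsulfanyl)methoxy]benzene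
Product: 13 1-(chloromethoxy)-3-[(3,5-dimethoxyphenoxy)methoxy]-5-methoxybenzene
Conditions: SO2Cl2 (1.0 equiv), CH2Cl2, −78 °C; cyclohexene, −78 → 0 °C; volatiles and the cyclohexene adduct stripped at 0.1 mbar, residue used at once
Reagents that add atoms: sulfuryl chloride, O=S(=O)(Cl)Cl
Why: Chlorinative O,S-acetal cleavage as in step 2; the existing diaryl formal has no sulfur and should survive at low temperature in the absence of acid.

Step 10
Reactants: 13 1-(chloromethoxy)-3-[(3,5-dimethoxyphenoxy)methoxy]-5-methoxybenzene; 11 2-bromo-3-[(3,5-dimethoxyphenoxy)methoxy]-5-methoxyphenol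
Product: 14 2-bromo-1-[(3,5-dimethoxyphenoxy)methoxy]-3-({3-[(3,5-dimethoxyphenoxy)methoxy]-5-methoxyphenoxy}methoxy)-5-methoxybenzene (open-chain tetramer A–OCH2O–B–OCH2O–C(Br)–OCH2O–D)
Conditions: NaH, DMF, 0 °C → rt
Reagents that add atoms: none
Why: Williamson-type alkylation of the 2-bromophenoxide by the α-chloro ether joins the two halves through the central O–CH2–O unit, the ortho bromine also shielding that carbon from C-alkylation.

Step 11
Reactants: 14 open-chain tetramer
Product: 17 triply O–CH2–O-bridged hexamethoxy bromoquaterphenyl, via singly bridged biaryl 15 (not isolated), via doubly bridged terphenyl 16 (not isolated)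
Conditions: boron-doped diamond anode, Pt cathode, undivided cell, Bu4NPF6 (0.1 M), (CF3)2CHOH, 14 kept near 1 mM by slow addition, constant current 1 mA/cm2, about 6 F/mol, 20 °C
Reagents that add atoms: none
Why: Proposed new method: at the anode a trialkoxyarene ring of 14 (an outer dimethoxy ring first, being the most easily oxidised) loses one electron to a radical cation that hexafluoroisopropanol keeps alive long enough for the tethered neighbour to attack through its carbon ortho to the acetal oxygen, a second electron and two protons are lost to restore both aromatic rings, and the sequence repeats from the more easily oxidised bridged biaryl 15 and then from terphenyl 16, six electrons in all with hydrogen evolved at the cathode. The closest known reaction type is the single intramolecular dehydrogenative coupling of two tethered alkoxyarenes to a seven-membered bridged biaryl, carried out anodically or with PhI(OCOCF3)2 or MoCl5; running three such closures in one operation along one chain is the untested part. Each of the three new rings is a seven-membered 1,3-dioxepine closed by aryl–aryl bond formation between the two aromatic carbons ortho to one O–CH2–O unit (written here as A–B, then B–C, then C–D, although the order is not essential). No stereocentre is created, and the B–C axis of 17 should arise racemic, which the target does not specify. The step needs coupling only between neighbours, only at ortho carbons and no fourth bond: the one-carbon tether lets only adjacent rings meet through a seven-membered transition state, bromine occupies the ring-C carbon between the two acetal oxygens so that exactly its two required carbons are free, and low substrate concentration with the charge held near 6 F/mol should hold back intermolecular coupling and over-oxidation. Which of its candidate carbons ring B uses for each bond does not matter, because every such positional isomer of 17 gives the same dodecaphenol in step 12.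

Step 12
Reactants: 17 triply O–CH2–O-bridged hexamethoxy bromoquaterphenyl
Product: 18 the target, bromoquaterphenyl dodecaol
Conditions: BBr3 (about 20 equiv), CH2Cl2, −78 °C → rt, argon; then ice-water, 0 °C
Reagents that add atoms: none
Why: Lewis-acid ether cleavage, in which BBr3 coordinates each ether oxygen and bromide attacks the methyl or methylene carbon (SN2), releasing MeBr and CH2Br2 and leaving aryl borates that hydrolyse to the twelve phenols while the aryl bromide stays inert.

**Compound list**

1 | 3,5-dimethoxyphenol | COc1cc(O)cc(OC)c1 | starting material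
2 | chloromethyl methyl sulfide | CSCCl | starting material
3 | 1,3-dimethoxy-5-[(methylsulfanyl)methoxy]benzene | COc1cc(OC)cc(OCSC)c1 | intermediate
4 | 1-(chloromethoxy)-3,5-dimethoxybenzene | COc1cc(OC)cc(OCCl)c1 | intermediate
5 | 5-methoxybenzene-1,3-diol (5-methoxyresorcinol) | COc1cc(O)cc(O)c1 | starting material
6 | 3-[(3,5-dimethoxyphenoxy)methoxy]-5-methoxyphenol | COc1cc(OC)cc(OCOc2cc(O)cc(OC)c2)c1 | intermediate
7 | 1-methoxy-3,5-bis(methoxymethoxy)benzene | COCOc1cc(OC)cc(OCOC)c1 | intermediate
8 | [4-methoxy-2,6-bis(methoxymethoxy)phenyl]lithium | [Li]c1c(OCOC)cc(OC)cc1OCOC | intermediate (not isolated)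
9 | 2-bromo-5-methoxy-1,3-bis(methoxymethoxy)benzene | COCOc1cc(OC)cc(OCOC)c1Br | intermediate
10 | 2-bromo-5-methoxybenzene-1,3-diol | COc1cc(O)c(Br)c(O)c1 | intermediate
11 | 2-bromo-3-[(3,5-dimethoxyphenoxy)methoxy]-5-methoxyphenol | COc1cc(OC)cc(OCOc2cc(OC)cc(O)c2Br)c1 | intermediate
12 | 1-[(3,5-dimethoxyphenoxy)methoxy]-3-methoxy-5-[(methylsulfanyl)methoxy]benzene | COc1cc(OC)cc(OCOc2cc(OC)cc(OCSC)c2)c1 | intermediate
13 | 1-(chloromethoxy)-3-[(3,5-dimethoxyphenoxy)methoxy]-5-methoxybenzene | COc1cc(OC)cc(OCOc2cc(OC)cc(OCCl)c2)c1 | intermediate
14 | open-chain tetramer: 2-bromo-1-[(3,5-dimethoxyphenoxy)methoxy]-3-({3-[(3,5-dimethoxyphenoxy)methoxy]-5-methoxyphenoxy}methoxy)-5-methoxybenzene | COc1cc(OC)cc(OCOc2cc(OC)cc(OCOc3cc(OC)cc(OCOc4cc(OC)cc(OC)c4)c3Br)c2)c1 | intermediate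
15 | singly bridged biaryl: rings A and B joined and tied by O–CH2–O into a dibenzo[d,f][1,3]dioxepine (A on the ring-B carbon between OMe and the bridge oxygen); ring B still carries the open O–CH2–O–C(Br)–O–CH2–O–D chain | COc1cc(OC)c2c(c1)OCOc3cc(OCOc4cc(OC)cc(OCOc5cc(OC)cc(OC)c5)c4Br)cc(OC)c3-2 | intermediate (not isolated)
16 | doubly bridged terphenyl: A–B and B–C bonds formed, each pair tied by O–CH2–O; ring C still carries the open O–CH2–O–D arm next to bromine | COc1cc(OC)c2c(c1)OCOc3cc4OCOc5c(Br)c(OCOc6cc(OC)cc(OC)c6)cc(OC)c5-c4c(OC)c3-2 | intermediate (not isolated)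
17 | triply bridged hexamethoxy bromoquaterphenyl: each neighbouring ring pair (A/B, B/C, C/D) bridged ortho,ortho' by O–CH2–O (three dibenzo[d,f][1,3]dioxepine rings); on ring B the aryl groups A and C flank the OMe carbon, on ring C the aryl groups B and D flank the OMe carbon and Br lies between the two bridge oxygens | COc1cc(OC)c2c(c1)OCOc3cc4OCOc5c(Br)c6OCOc7cc(OC)cc(OC)c7-c6c(OC)c5-c4c(OC)c3-2 | intermediate
18 | target: 2,4,6-trihydroxyphenyl (ring A) – 2,4,6-trihydroxy-1,3-phenylene (ring B) – 5-bromo-2,4,6-trihydroxy-1,3-phenylene (ring C) – 2,4,6-trihydroxyphenyl (ring D) | Oc1cc(O)c(-c2c(O)cc(O)c(-c3c(O)c(Br)c(O)c(-c4c(O)cc(O)cc4O)c3O)c2O)c(O)c1 | target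

**Totals**

Total step count: 12. Longest linear sequence: 8 steps (1 → 3 → 4 → 6 → 12 → 13 → 14 → 17 → 18).

**Steps most likely to fail**

1. Step 11 (anodic triple coupling). The bridged biaryl and terphenyl formed on the way are flatter and easier to oxidise than 14, so they may be oxidised further before the last ring closes, and the free para carbons of rings A and D may couple between molecules. The fallback drops the tether and builds the three aryl–aryl bonds by known cross-coupling; it sets out from 1 and returns at 18.
   - O-Methylation of 1 (MeI, K2CO3, acetone) would give 1,3,5-trimethoxybenzene F1.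
   - NBS in MeCN would give 2-bromo-1,3,5-trimethoxybenzene F2.
   - Two equivalents of NIS with catalytic CF3CO2H would give 2-bromo-4,6-diiodo-1,3,5-trimethoxybenzene F3.
   - Twofold Suzuki–Miyaura coupling with 2,4,6-trimethoxyphenylboronic acid (Pd(OAc)2, SPhos, K3PO4, toluene) at the two C–I bonds, which react ahead of the hindered C–Br bond, would give the symmetrical 5'-bromo-nonamethoxy-1,1':3',1''-terphenyl F4.
   - The four remaining ring hydrogens of F4 are equivalent, so one equivalent of NIS would give a single monoiodide, 5'-bromo-3-iodo-nonamethoxy-1,1':3',1''-terphenyl F5.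
   - A third Suzuki–Miyaura coupling with the same boronic acid would give the dodecamethyl ether of the target F6, and BBr3 in CH2Cl2 would convert it into 18.

2. Step 9 (chloromethyl ether from the dimeric methylthiomethyl ether). Electrophilic chlorination or sulfenylation of the two trialkoxyarene rings may compete with S-chlorination, and the chloromethyl ether may hydrolyse before use. The same hazard exists in step 2, but there the product is cheap and distillable. The fallback avoids the activated intermediate and sets out from 6 (with 11), returning at 14.
   - The phenols 6 (in excess) and 11 are joined in a statistical crossed formal formation with CH2Br2 and Cs2CO3 in DMF at 60 °C.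
   - 14 is then separated by chromatography from the bromine-free symmetrical formal bis{3-[(3,5-dimethoxyphenoxy)methoxy]-5-methoxyphenoxy}methane F7 and from the minor dibromo formal bis{2-bromo-3-[(3,5-dimethoxyphenoxy)methoxy]-5-methoxyphenoxy}methane F8.

3. Step 12 (global unmasking). The CH2 fragments released from the three bridges may re-attach to the very nucleophilic phloroglucinol rings by Friedel–Crafts alkylation. The two methyl ethers flanked by aryl groups may cleave incompletely, and bromine may migrate, or the polyphenol oxidise in air, during the acidic quench. The fallback unmasks in two stages, setting out from 17 and returning at 18.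
   - BCl3 in CH2Cl2 at −78 → 0 °C with pentamethylbenzene as a trap for cationic CH2 fragments should cleave only the three bridges, since BCl3 spares unactivated aryl methyl ethers. This would give the hexamethoxy bromoquaterphenyl hexaol F9.
   - F9 would then be demethylated with BBr3 at high dilution, with a cold buffered quench under argon, to give 18.

**Further compounds**

F1 | step 11 | 1,3,5-trimethoxybenzene | COc1cc(OC)cc(OC)c1
F2 | step 11 | 2-bromo-1,3,5-trimethoxybenzene | COc1cc(OC)c(Br)c(OC)c1
F3 | step 11 | 2-bromo-4,6-diiodo-1,3,5-trimethoxybenzene | COc1c(I)c(OC)c(Br)c(OC)c1I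
F4 | step 11 | 5'-bromo-2,2',2'',4,4',4'',6,6',6''-nonamethoxy-1,1':3',1''-terphenyl | COc1cc(OC)c(c(OC)c1)-c2c(OC)c(Br)c(OC)c(c2OC)-c3c(OC)cc(OC)cc3OC
F5 | step 11 | 5'-bromo-3-iodo-2,2',2'',4,4',4'',6,6',6''-nonamethoxy-1,1':3',1''-terphenyl | COc1cc(OC)c(c(OC)c1I)-c2c(OC)c(Br)c(OC)c(c2OC)-c3c(OC)cc(OC)cc3OC
F6 | step 11 | dodecamethyl ether of 18 | COc1cc(OC)c(-c2c(OC)cc(OC)c(-c3c(OC)c(Br)c(OC)c(-c4c(OC)cc(OC)cc4OC)c3OC)c2OC)c(OC)c1
F7 | step 9 | bis{3-[(3,5-dimethoxyphenoxy)methoxy]-5-methoxyphenoxy}methane | COc1cc(OC)cc(OCOc2cc(OC)cc(OCOc3cc(OC)cc(OCOc4cc(OC)cc(OC)c4)c3)c2)c1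
F8 | step 9 | bis{2-bromo-3-[(3,5-dimethoxyphenoxy)methoxy]-5-methoxyphenoxy}methane | COc1cc(OC)cc(OCOc2cc(OC)cc(OCOc3cc(OC)cc(OCOc4cc(OC)cc(OC)c4)c3Br)c2Br)c1
F9 | step 12 | hexamethoxy bromoquaterphenyl hexaol (17 without its three CH2 bridges) | COc1cc(OC)c(c(O)c1)-c2c(O)cc(O)c(c2OC)-c3c(O)c(Br)c(O)c(c3OC)-c4c(O)cc(OC)cc4OC
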